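Oak and elm hold the same charge, 13 mM starting material and 0.260 mM protic impurity, and differ in time of reading.

    starting material ⇌ ring (K1 = 4.0, k1 = 0.13 /min)
    starting material + starting material ⇌ open dimer (K2 = 95 /M, k2 = 15 /M/min)
    starting material + ring → side product (k3 = 3.9 /M/min)
    starting material + protic impurity → quenched substrate (k4 = 580 /M/min)

| setting | oak | elm |
|---|---|---|
| starting material | 13 mM | 13 mM |
| protic impurity | 0.260 mM | 0.260 mM |
| time | 40 min | 80 min |

- percentages count the starting material that a species holds: one open dimer or side product counts as two
- a step written with two of one species runs at k times the square of its concentration and takes two of it each time
- run time (oak): 40 min

* which of the two there is more of at the end, counted by the starting material in each, oak (ring / side product)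
* which of the two there is more of at the end, counted by the starting material in each, elm (ring / side product)
* ring at the end, in percent of the starting material charged, oak
* ring at the end, in percent of the starting material charged, elm

The impurity is the small thing, so it is taken off first. With starting material held at its charge, the impurity has a half-life of 0.0919 min, shorter than the 4.27 min relaxation of the ring equilibrium, so it removes its own amount and leaves a pool, c(starting material) + c(ring), of 12.7 mM.

That relaxation is also short against 40 min, so the reckoning treats the ring as a pre-equilibrium: ring holds a share 0.800 of the pool. Side product forms at 3.9 /M/min times the two shares times the pool squared, and each turn takes two of the pool. The pool therefore falls to its start over one plus N, where N is two times that constant, the two shares, the starting pool and the time. This gives 0.636 for oak and 1.27 for elm.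

N, the drain number, is the starting material lost to side product per unit of pool still standing. Side product over ring is thus N over the ring share, which puts ring ahead in oak and side product ahead in elm, with ring at 47.9 % in oak and 34.5 % in elm.

The open dimer stands outside N. At equilibrium with the pool so split, it holds 9.68 % of the starting pool, and that cuts the drain rate by the factor 0.816. N for elm then becomes 1.04, still above the ring share, and N for oak moves further below it, so the order stands in both flasks.

The forecast, with “the slow drain through starting material + ring to side product erodes the pool”, also has ring ahead in oak and side product ahead in elm, but puts ring higher than this reckoning at 50 % and 37 %.

Oak gives ring 47.5 % against side product 33.0 %, and elm gives ring 36.9 % against side product 50.5 %. For the flask oak left until 1.0 h, N is 0.954 before the open dimer factor, above the ring share, and 0.778 after it, below the ring share, so the reckoning leaves the order open, with ring between 40.1 % and 44.1 %. That flask holds ring 42.1 % and, narrowly ahead of it, side product 43.1 %.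

The constants were set for the occasion.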